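**Plan**

- Retrosynthesis: the target is a C2-symmetric 20-membered diolide (ring atoms O1, C2–C10, O11, C12–C20). Both central sp2–sp2 bonds of its two (Z,Z)-dienes, C4–C5 and C14–C15, are cut, giving two identical molecules of ester 19; the ester C–O bond then gives alcohol 12 and acid 17.
- Enabling feature: the twofold axis; each cut bond lies between two alkene carbons, so one end can be an iodide and the other a stannane (head-to-tail only); one half alone would have to close to a strained ten-membered (Z,Z)-dienolide, so two halves should join before the ring closes.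
- Forward: the oxazole is made first, then the chain of one half is grown from C10 towards C5 (aldehyde 4, crotylboration, hydroformylation to a lactol, alkyne, (Z)-alkenylstannane 12) and esterified with 17; the single ring closure is the last step.
- Stereochemistry: C9/C10 (and C19/C20) are set together by one reagent-controlled (Z)-crotylboration. The four Z double bonds are carried in, two from anti-carbomagnesiation/iodination (17) and two from syn-hydrozirconation of a stannylalkyne (12), and kept by a stereoretentive coupling.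

Key step: step 11

Assumption: (−)-Ipc2BOMe is the borinate derived from (+)-α-pinene, and its (Z)-crotyl derivative is taken to add to the Si face of the unbranched aldehyde 4; lactol 8 is carried as its anomeric mixture.

**Route**

Step 1
Reactants: 1 ethyl 3,3-diethoxypropanoate
Product: 3 5-(2,2-diethoxyethyl)-1,3-oxazole, via isocyano ketone 2 (not isolated)
Conditions: MeNC (2.2 equiv), nBuLi (2.2 equiv), THF, −78 °C; then 1, −78 to 0 °C; AcOH quench
Reagents that add atoms: methyl isocyanide, C[N+]#[C-]
Why: Schöllkopf oxazole synthesis, in which (isocyanomethyl)lithium acylates at the ester carbonyl, a second equivalent deprotonates isocyano ketone 2 and the enolate oxygen closes onto the isocyanide carbon to give the 5-substituted oxazole, the acetal being inert to base.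

Step 2
Reactants: 3 5-(2,2-diethoxyethyl)-1,3-oxazole
Product: 4 2-(1,3-oxazol-5-yl)acetaldehyde
Conditions: Amberlyst-15 (H+ form), acetone/H2O, rt; filtered, concentrated cold, used at once
Reagents that add atoms: water, O
Why: Acid-catalysed acetal hydrolysis, which the weakly basic oxazole should tolerate, with the labile aldehyde taken on without chromatography.

Step 3
Reactants: 4 2-(1,3-oxazol-5-yl)acetaldehyde
Product: 6 (2R,3R)-3-methyl-1-(1,3-oxazol-5-yl)pent-4-en-2-ol, via borinate 5 (not isolated)
Conditions: cis-2-butene, KOtBu, nBuLi, THF, −78 to −45 °C; (−)-Ipc2BOMe, −78 °C; BF3·OEt2; then 4, −78 °C; NaOH, H2O2, 0 °C to rt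
Reagents that add atoms: (Z)-crotyldiisopinocampheylborane, C/C=C\CB([C@@H]1C[C@@H]2C[C@@H](C2(C)C)[C@H]1C)[C@@H]1C[C@@H]2C[C@@H](C2(C)C)[C@H]1C, formed in the flask from cis-2-butene, C/C=C\C
Why: Brown asymmetric crotylboration through a closed chair transition state, in which the Z-crotyl geometry gives the syn relationship and the isopinocampheyl groups direct the crotyl unit to the Si face of the aldehyde, so both stereocentres of each half of the target are set here by reagent control.

Step 4
Reactants: 6 (2R,3R)-3-methyl-1-(1,3-oxazol-5-yl)pent-4-en-2-ol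
Product: 8 (5R,6R)-5-methyl-6-(1,3-oxazol-5-ylmethyl)oxan-2-ol as an anomeric mixture, via hydroxy aldehyde 7 (not isolated)
Conditions: Rh(acac)(CO)2 (2 mol%), BIPHEPHOS (4 mol%), CO/H2 (1:1, 5 bar), THF, 60 °C
Reagents that add atoms: carbon monoxide, [C-]#[O+]
Why: Linear-selective rhodium-catalysed hydroformylation of the terminal alkene (bulky bisphosphite ligand, allylic branching) should place the formyl group on the terminal carbon, and δ-hydroxy aldehyde 7 closes to the six-membered lactol, whose anomeric centre is removed in step 5.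

Step 5
Reactants: 8 (5R,6R)-5-methyl-6-(1,3-oxazol-5-ylmethyl)oxan-2-ol
Product: 9 (2R,3R)-3-methyl-1-(1,3-oxazol-5-yl)hept-6-yn-2-ol
Conditions: dimethyl (1-diazo-2-oxopropyl)phosphonate, K2CO3, MeOH, 0 °C to rt
Reagents that add atoms: dimethyl (1-diazo-2-oxopropyl)phosphonate, CC(=O)C(=[N+]=[N-])P(=O)(OC)OC
Why: Seyferth–Gilbert homologation with the Ohira–Bestmann reagent, in which ring–chain tautomerism of lactol 8 in basic methanol exposes its open-chain hydroxy aldehyde form (the compound already numbered 7), whose formyl group is converted into the terminal alkyne with the secondary hydroxyl left free, the stereocentres being remote from the basic site.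

Step 6
Reactants: 9 (2R,3R)-3-methyl-1-(1,3-oxazol-5-yl)hept-6-yn-2-ol
Product: 12 (2R,3R,6Z)-3-methyl-1-(1,3-oxazol-5-yl)-7-(tributylstannyl)hept-6-en-2-ol, via bis-stannyl alkyne 10 (not isolated), via stannyl zirconocenyl alkene 11 (not isolated)
Conditions: Bu3SnOMe (2.2 equiv), ZnBr2 (5 mol%), THF, rt, then volatiles removed; Cp2Zr(H)Cl (2.5 equiv), THF, rt; H2O; Et3N-deactivated silica
Reagents that add atoms: tributyltin methoxide, CCCC[Sn](CCCC)(CCCC)OC
Why: The tin alkoxide stannylates the alkyne C–H and the O–H without strong base, sparing the acidic oxazole C2–H, and syn-hydrozirconation of the 1-stannylalkyne places zirconium on the tin-bearing carbon so that protonolysis with retention should give the (Z)-alkenylstannane.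

Step 7
Reactants: 13 prop-2-yn-1-ol
Product: 15 (2Z)-3-iodo-2-methylprop-2-en-1-ol, via magnesium chelate 14 (not isolated)
Conditions: MeMgBr (3 equiv), CuI (10 mol%), THF, −10 °C to rt; then I2, −78 to 0 °C
Reagents that add atoms: methylmagnesium bromide, C[Mg]Br; iodine, II
Why: Copper-catalysed anti-carbomagnesiation of the propargylic alkoxide puts methyl on C2 and magnesium on C3 cis to the CH2O group in chelate 14, and iodinolysis with retention fixes the Z geometry.

Step 8
Reactants: 15 (2Z)-3-iodo-2-methylprop-2-en-1-ol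
Product: 16 (2Z)-3-iodo-2-methylprop-2-enal
Conditions: MnO2 (excess), CH2Cl2, rt, dark
Reagents that add atoms: none
Why: Chemoselective allylic oxidation under neutral conditions, which should avoid acid- or nucleophile-induced Z to E isomerisation of the β-iodoenal.

Step 9
Reactants: 16 (2Z)-3-iodo-2-methylprop-2-enal
Product: 17 (2Z)-3-iodo-2-methylprop-2-enoic acid
Conditions: NaClO2, NaH2PO4, 2-methyl-2-butene, tBuOH/H2O, 0 °C to rt
Reagents that add atoms: sodium chlorite, [Na+].[O-]Cl=O
Why: Pinnick oxidation of the enal with a hypochlorite scavenger, whose buffered conditions should keep the alkenyl iodide and its Z geometry.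

Step 10
Reactants: 12 (2R,3R,6Z)-3-methyl-1-(1,3-oxazol-5-yl)-7-(tributylstannyl)hept-6-en-2-ol; 17 (2Z)-3-iodo-2-methylprop-2-enoic acid
Product: 19 (2R,3R,6Z)-3-methyl-1-(1,3-oxazol-5-yl)-7-(tributylstannyl)hept-6-en-2-yl (2Z)-3-iodo-2-methylprop-2-enoate, via mixed anhydride 18 (not isolated)
Conditions: 2-methyl-6-nitrobenzoic anhydride (MNBA), Et3N, DMAP (cat.), CH2Cl2, 0 °C to rt
Reagents that add atoms: none
Why: Shiina esterification, in which the acid is activated as mixed anhydride 18 and transferred by DMAP to the secondary alcohol with retention at the carbinol carbon, the basic chloride-free medium sparing the alkenylstannane and the Z-iodoenoate.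

Step 11
Reactants: 19 (2R,3R,6Z)-3-methyl-1-(1,3-oxazol-5-yl)-7-(tributylstannyl)hept-6-en-2-yl (2Z)-3-iodo-2-methylprop-2-enoate (two molecules)
Product: 21 CNP0414419.1 [(3Z,5Z,9R,10R,13Z,15Z,19R,20R)-3,9,13,19-tetramethyl-10,20-bis(1,3-oxazol-5-ylmethyl)-1,11-dioxacycloicosa-3,5,13,15-tetraene-2,12-dione], via linear dimer 20 (not isolated)
Conditions: Cu(O2CC4H3S) (CuTC, 6 equiv), NMP (0.02 M), 0 °C to rt, argon, dark
Reagents that add atoms: none
Why: Tin-to-copper transmetalation of the (Z)-alkenylstannane of one molecule of 19 gives an alkenylcopper (monovalent copper) that adds oxidatively to the (Z)-β-iodoenoate of a second molecule and eliminates reductively from trivalent copper to give linear dimer 20, and the same sequence within 20 then forms the second diene bond. The closest known reaction type is the palladium-free, copper thiophene-2-carboxylate-mediated Stille-type coupling of alkenylstannanes with alkenyl iodides, which is known for head-to-tail cyclodimerisation of stannyl/iodo ester monomers to sixteen-membered macrodiolides. The 20-membered ring is closed by intramolecular sp2–sp2 coupling at C4–C5 (ring numbering), a head-to-tail macrocyclisation of 20. No stereocentre is formed: the C9/C10 and C19/C20 pairs come unchanged from 19, and the four Z double bonds should arise with retention at both carbon termini. The step needs the cyclodimer over the ten-membered monomeric lactone, over linear oligomers and over protodestannylation; the medium-ring strain and forced diene twist of the monomeric (Z,Z)-dienolide, the absence of any homocoupling channel, moderate dilution and fast copper-mediated coupling should secure this. Because two homochiral halves are joined, any minor enantiomer of 19 should end up mainly in a separable heterochiral diastereomer, so the enantiomeric purity of 21 should exceed that of 19.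

**Compound list**

1 | ethyl 3,3-diethoxypropanoate | CCOC(=O)CC(OCC)OCC | starting material
2 | 4,4-diethoxy-1-isocyanobutan-2-one | CCOC(CC(=O)C[N+]#[C-])OCC | intermediate
3 | 5-(2,2-diethoxyethyl)-1,3-oxazole | CCOC(Cc1cnco1)OCC | intermediate
4 | 2-(1,3-oxazol-5-yl)acetaldehyde | O=CCc1cnco1 | intermediate
5 | (2R,3R)-3-methyl-1-(1,3-oxazol-5-yl)pent-4-en-2-yl bis[(1R,2S,3R,5R)-2,6,6-trimethylbicyclo[3.1.1]hept-3-yl]borinate | C=C[C@@H](C)[C@@H](Cc1cnco1)OB([C@@H]1C[C@@H]2C[C@@H](C2(C)C)[C@H]1C)[C@@H]1C[C@@H]2C[C@@H](C2(C)C)[C@H]1C | intermediate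
6 | (2R,3R)-3-methyl-1-(1,3-oxazol-5-yl)pent-4-en-2-ol | C=C[C@@H](C)[C@@H](Cc1cnco1)O | intermediate
7 | (4R,5R)-5-hydroxy-4-methyl-6-(1,3-oxazol-5-yl)hexanal | O=CCC[C@@H](C)[C@@H](Cc1cnco1)O | intermediate
8 | (5R,6R)-5-methyl-6-(1,3-oxazol-5-ylmethyl)oxan-2-ol (anomeric mixture) | C[C@@H]1CCC(O)O[C@@H]1Cc1cnco1 | intermediate
9 | (2R,3R)-3-methyl-1-(1,3-oxazol-5-yl)hept-6-yn-2-ol | C#CCC[C@@H](C)[C@@H](Cc1cnco1)O | intermediate
10 | tributyl{[(2R,3R)-3-methyl-1-(1,3-oxazol-5-yl)-7-(tributylstannyl)hept-6-yn-2-yl]oxy}stannane | CCCC[Sn](CCCC)(CCCC)C#CCC[C@@H](C)[C@@H](Cc1cnco1)O[Sn](CCCC)(CCCC)CCCC | intermediate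
11 | chlorobis(cyclopentadienyl)[(1Z,5R,6R)-5-methyl-7-(1,3-oxazol-5-yl)-1-(tributylstannyl)-6-[(tributylstannyl)oxy]hept-1-en-1-yl]zirconium | CCCC[Sn](CCCC)(CCCC)/C(=C\CC[C@@H](C)[C@@H](Cc1cnco1)O[Sn](CCCC)(CCCC)CCCC)[Zr](Cl)(C1C=CC=C1)C1C=CC=C1 | intermediate
12 | (2R,3R,6Z)-3-methyl-1-(1,3-oxazol-5-yl)-7-(tributylstannyl)hept-6-en-2-ol | CCCC[Sn](CCCC)(CCCC)/C=C\CC[C@@H](C)[C@@H](Cc1cnco1)O | intermediate
13 | prop-2-yn-1-ol | C#CCO | starting material
14 | 4-methyl-2,5-dihydro-1,2-oxamagnesole | CC1=C[Mg]OC1 | intermediate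
15 | (2Z)-3-iodo-2-methylprop-2-en-1-ol | C/C(CO)=C/I | intermediate
16 | (2Z)-3-iodo-2-methylprop-2-enal | C/C(C=O)=C/I | intermediate
17 | (2Z)-3-iodo-2-methylprop-2-enoic acid | C/C(=C/I)C(=O)O | intermediate
18 | (2Z)-3-iodo-2-methylprop-2-enoic 2-methyl-6-nitrobenzoic anhydride | C/C(=C/I)C(=O)OC(=O)c1c(C)cccc1[N+](=O)[O-] | intermediate
19 | (2R,3R,6Z)-3-methyl-1-(1,3-oxazol-5-yl)-7-(tributylstannyl)hept-6-en-2-yl (2Z)-3-iodo-2-methylprop-2-enoate | CCCC[Sn](CCCC)(CCCC)/C=C\CC[C@@H](C)[C@@H](Cc1cnco1)OC(=O)/C(C)=C\I | intermediate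
20 | (2R,3R,6Z)-3-methyl-1-(1,3-oxazol-5-yl)-7-(tributylstannyl)hept-6-en-2-yl (2Z,4Z,8R,9R)-9-{[(2Z)-3-iodo-2-methylprop-2-enoyl]oxy}-2,8-dimethyl-10-(1,3-oxazol-5-yl)deca-2,4-dienoate | CCCC[Sn](CCCC)(CCCC)/C=C\CC[C@@H](C)[C@@H](Cc1cnco1)OC(=O)/C(C)=C\C=C/CC[C@@H](C)[C@@H](Cc1cnco1)OC(=O)/C(C)=C\I | intermediate
21 | CNP0414419.1, (3Z,5Z,9R,10R,13Z,15Z,19R,20R)-3,9,13,19-tetramethyl-10,20-bis(1,3-oxazol-5-ylmethyl)-1,11-dioxacycloicosa-3,5,13,15-tetraene-2,12-dione | C/C1=C/C=C\CC[C@@H](C)[C@@H](Cc2cnco2)OC(=O)/C(C)=C\C=C/CC[C@@H](C)[C@@H](Cc2cnco2)OC1=O | target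

**Step count and risks**

Total steps: 11. Longest linear sequence: 8 (steps 1–6, 10, 11).

Steps most likely to fail:

1. Step 11. The processes at risk are closure of the ten-membered monomeric lactone, linear oligomerisation outrunning closure of the 20-membered ring, and protodestannylation before coupling. The fallback builds the open chain stepwise and closes the ring by an unambiguously intramolecular coupling at the alkyne oxidation level; it sets out from 9, 12 and 17 and returns at 21. Alkynol 9 would be esterified with 17 (MNBA, Et3N, DMAP) to alkynyl iodoacrylate F1. Stille coupling of 12 with F1 (Pd2(dba)3, AsPh3, NMP, rt) would give hydroxy dienoate F2, and a second esterification with 17 would give iodoacrylate F3. Intramolecular Sonogashira coupling under high dilution (Pd(PPh3)4, CuI, iPr2NH, THF, slow addition) would close the ring as dienyne macrodiolide F4. Z-selective semi-reduction of the conjugated enyne (Zn activated with Cu(OAc)2 and AgNO3, MeOH/H2O) would then give 21.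

2. Step 6. The processes at risk are incomplete or unselective stannylation, attack of the zirconium hydride on the oxazole, and loss of tin by protonolysis during isolation. The fallback avoids the alkyne and sets out from lactol 8, returning at 12. Stork–Zhao olefination of 8 (ylide from (iodomethyl)triphenylphosphonium iodide and NaN(SiMe3)2, THF/DMPU, −78 to −20 °C, excess ylide) would give (Z)-alkenyl iodide F5. Palladium-catalysed stannylation (Pd(PPh3)4, Bu3SnSnBu3, THF, 60 °C) would convert F5 into 12.

3. Step 3. The processes at risk are enolisation and self-condensation of the heteroarylacetaldehyde 4 before it meets the borane, and erosion of facial selectivity by aldehyde that has partly decomposed. The fallback runs the crotylboration on a stable acetal aldehyde and builds the oxazole afterwards; it sets out from 1 and returns at 6. Reduction of 1 (iBu2AlH, toluene, −78 °C) would give 3,3-diethoxypropanal F6. The same (Z)-crotylboration would give homoallylic alcohol F7, and silylation (TBSOTf, 2,6-lutidine) would give silyl ether F8. Mild acetal hydrolysis (aq. AcOH, THF) would give β-silyloxy aldehyde F9, and van Leusen oxazole synthesis (TosMIC, K2CO3, MeOH) would give oxazole silyl ether F10. Desilylation with Bu4NF would return 6.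

**Further compounds**

F1 | step 11 | (2R,3R)-3-methyl-1-(1,3-oxazol-5-yl)hept-6-yn-2-yl (2Z)-3-iodo-2-methylprop-2-enoate | C#CCC[C@@H](C)[C@@H](Cc1cnco1)OC(=O)/C(C)=C\I
F2 | step 11 | (2R,3R)-3-methyl-1-(1,3-oxazol-5-yl)hept-6-yn-2-yl (2Z,4Z,8R,9R)-9-hydroxy-2,8-dimethyl-10-(1,3-oxazol-5-yl)deca-2,4-dienoate | C#CCC[C@@H](C)[C@@H](Cc1cnco1)OC(=O)/C(C)=C\C=C/CC[C@@H](C)[C@@H](Cc1cnco1)O
F3 | step 11 | (2R,3R)-3-methyl-1-(1,3-oxazol-5-yl)hept-6-yn-2-yl (2Z,4Z,8R,9R)-9-{[(2Z)-3-iodo-2-methylprop-2-enoyl]oxy}-2,8-dimethyl-10-(1,3-oxazol-5-yl)deca-2,4-dienoate | C#CCC[C@@H](C)[C@@H](Cc1cnco1)OC(=O)/C(C)=C\C=C/CC[C@@H](C)[C@@H](Cc1cnco1)OC(=O)/C(C)=C\I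
F4 | step 11 | (3Z,9R,10R,13Z,15Z,19R,20R)-3,9,13,19-tetramethyl-10,20-bis(1,3-oxazol-5-ylmethyl)-1,11-dioxacycloicosa-3,13,15-trien-5-yne-2,12-dione | C/C1=C/C#CCC[C@@H](C)[C@@H](Cc2cnco2)OC(=O)/C(C)=C\C=C/CC[C@@H](C)[C@@H](Cc2cnco2)OC1=O
F5 | step 6 | (2R,3R,6Z)-7-iodo-3-methyl-1-(1,3-oxazol-5-yl)hept-6-en-2-ol | I/C=C\CC[C@@H](C)[C@@H](Cc1cnco1)O
F6 | step 3 | 3,3-diethoxypropanal | CCOC(CC=O)OCC
F7 | step 3 | (3R,4R)-1,1-diethoxy-4-methylhex-5-en-3-ol | C=C[C@@H](C)[C@@H](CC(OCC)OCC)O
F8 | step 3 | tert-butyl{[(3R,4R)-1,1-diethoxy-4-methylhex-5-en-3-yl]oxy}dimethylsilane | C=C[C@@H](C)[C@@H](CC(OCC)OCC)O[Si](C)(C)C(C)(C)C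
F9 | step 3 | (3R,4R)-3-[(tert-butyldimethylsilyl)oxy]-4-methylhex-5-enal | C=C[C@@H](C)[C@@H](CC=O)O[Si](C)(C)C(C)(C)C
F10 | step 3 | 5-[(2R,3R)-2-[(tert-butyldimethylsilyl)oxy]-3-methylpent-4-en-1-yl]-1,3-oxazole | C=C[C@@H](C)[C@@H](Cc1cnco1)O[Si](C)(C)C(C)(C)C
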